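**Retrosynthetic overview**
1. Target 12 ⇐ triol 10 by threefold O‑angeloylation with angelic acid 11.
2. Triol 10 ⇐ β‑hydroxy ketone 8: the C5 carbinol by C3–OH‑directed anti reduction, the C3–O bond by conjugate borylation/oxidation of enone 6.
3. Enone 6 ⇐ ene‑dione 5 by a catalyst‑controlled β‑methyl C–H acetoxylation; this C–O bond formation is the key step and sets the quaternary C6 centre.
4. Ene‑dione 5 ⇐ longiverbenone 2 by C3–C4 dehydrogenation and allylic oxidation at C5; 2 ⇐ (+)‑α‑longipinene 1 by allylic oxidation at C11.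
5. No ring is built: the cyclobutane, the six‑membered and the seven‑membered ring all come intact from 1.

Assumption: commercial (+)‑α‑longipinene is the (1R,2S,7R,8R) enantiomer drawn as 1 (assigned from memory, not checked); α‑longipinene locants are kept for every compound (cyclobutane C1, C2, C7, C8; bridge C3–C6; bridge C9–C11).

**Step 1**
Reactants: 1 (+)‑α‑longipinene
Product: 2 longiverbenone (1R,2R,7S,8R)-2,6,6,9-tetramethyltricyclo[5.4.0.0^{2,8}]undec-9-en-11-one
Conditions: Rh2(cap)4 (1 mol %), t‑BuOOH (70% aq, 5 equiv), K2CO3 (cat.), CH2Cl2, rt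
Reagents that add atoms: tert‑butyl hydroperoxide, CC(C)(C)OO
Why: Rh‑caprolactamate/TBHP allylic oxidation takes the only secondary allylic hydrogens (C11; the C8 bridgehead C–H lies in the nodal plane of the alkene) and gives the enone just as α‑pinene gives verbenone, with no stereocentre touched.

**Step 2**
Reactants: 2 longiverbenone
Product: 3 (1R,2R,7S,8R)-2,6,6,9-tetramethyltricyclo[5.4.0.0^{2,8}]undeca-3,9-dien-11-one
Conditions: (Bu4N)4W10O32 (2 mol %), Co(dmgH)2(py)Cl (3 mol %), MeCN, 390 nm LED, Ar sweep, rt, to about 50% conversion, recycle 2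
Reagents that add atoms: none
Why: Decatungstate HAT/cobaloxime acceptorless dehydrogenation: the electrophilic W–O• avoids the enone‑deactivated top half and abstracts from the exposed C4 (or C3) methylene, and the cobaloxime then removes the neighbouring C3–H, not the C5–H flanked by the gem‑dimethyl pair, giving the Δ3 olefin.

**Step 3**
Reactants: 3 the Δ3 dienone
Product: 5 (1R,2R,7S,8R)-2,6,6,9-tetramethyltricyclo[5.4.0.0^{2,8}]undeca-3,9-diene-5,11-dione, via allylic alcohol 4 (not isolated)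
Conditions: SeO2 (0.3 equiv), t‑BuOOH (3 equiv), CH2Cl2, rt; Na2SO3 wash; then Dess–Martin periodinane, NaHCO3, CH2Cl2, 0 °C to rt
Reagents that add atoms: tert‑butyl hydroperoxide, CC(C)(C)OO (terminal O source, relayed by catalytic SeO2, O=[Se]=O)
Why: Sharpless SeO2/TBHP allylic hydroxylation (ene reaction then [2,3] shift) can only oxygenate C5, the sole allylic carbon bearing hydrogen (C2 is quaternary), and Dess–Martin oxidation converges both C5 epimers of 4 to the enone.

**Step 4**
Reactants: 5 the ene‑dione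
Product: 6 [(1R,2R,6S,7S,8R)-2,6,9-trimethyl-5,11-dioxotricyclo[5.4.0.0^{2,8}]undeca-3,9-dien-6-yl]methyl acetate
Conditions: Pd(OAc)2 (10 mol %), tert‑leucine (25 mol %; enantiomer as required for the 6S product, found by screen), 3‑nitro‑5‑(trifluoromethyl)‑2‑pyridone (20 mol %), 1‑fluoro‑2,4,6‑trimethylpyridinium triflate (1.5 equiv), AcOH/HFIP 1:4, 60 °C
Reagents that add atoms: acetic acid, CC(=O)O
Why: Proposed new method: a chiral amino‑acid transient directing group condenses reversibly at the C5 ketone (N‑substituent anti to quaternary C6, so Pd sits syn to the gem‑dimethyl group), pyridone‑assisted concerted metalation–deprotonation closes a five‑membered palladacycle on one methyl, the tert‑butyl group of the imine making the two diastereotopic methyl transition states unequal so that the amino‑acid enantiomer selects the methyl that gives (6S), and the bystanding F+ oxidant takes Pd(II) to Pd(IV), from which acetate forms the C–O bond; the C11 imine has only the out‑of‑plane C7 methine in reach and is a spectator; closest known reaction types are oxime‑directed Pd(II)/Pd(IV) β‑C(sp3)–H acetoxylation of ketone derivatives and amino‑acid transient‑directing‑group β‑C–H arylation of ketones.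

**Step 5**
Reactants: 6 the acetoxymethyl ene‑dione
Product: 8 [(1R,2R,3R,6S,7S,8R)-3-hydroxy-2,6,9-trimethyl-5,11-dioxotricyclo[5.4.0.0^{2,8}]undec-9-en-6-yl]methyl acetate, via boronate 7 (not isolated)
Conditions: CuCl (5 mol %), Josiphos (5.5 mol %, antipode chosen by screen), NaOt‑Bu (10 mol %), B2pin2 (1.2 equiv), MeOH (2 equiv), THF, rt; then NaBO3·4H2O, THF/H2O, rt
Reagents that add atoms: bis(pinacolato)diboron, CC1(C)OB(OC1(C)C)B1OC(C)(C)C(C)(C)O1 (boron in 7 only); sodium perborate, [Na+].[Na+].O[B-]1(O)OO[B-](O)(O)OO1 (the C3 oxygen of 8)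
Why: Cu(I)‑catalysed asymmetric conjugate borylation adds Bpin only to the enone that has a β‑hydrogen (the β,β‑disubstituted C9 enone is inert), the ligand antipode being chosen so that boron enters C3 on the ring face of the CH2OAc group (3R), and perborate oxidation replaces B by OH with retention under conditions too mild for β‑elimination.

**Step 6**
Reactants: 8 the β‑hydroxy ketone
Product: 10 (1R,2R,3R,5R,6S,7S,8R)-3,5-dihydroxy-6-(hydroxymethyl)-2,6,9-trimethyltricyclo[5.4.0.0^{2,8}]undec-9-en-11-one, via diol acetate 9 (not isolated)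
Conditions: Me4NBH(OAc)3 (5 equiv), MeCN/AcOH 1:1, −20 °C to rt; aqueous work‑up; then K2CO3 (0.2 equiv), MeOH, rt
Reagents that add atoms: none
Why: Evans–Saksena directed reduction: the C3 alkoxy‑acetoxyborohydride delivers hydride intramolecularly to the C5 ketone from the face of the C3 oxygen, so the new C5–OH is anti to C3–OH (5R) while the undirected C11 enone is untouched, and methanolysis then frees the primary alcohol.

**Step 7**
Reactants: 10 the triol; 11 angelic acid
Product: 12 [(1R,2R,3R,5R,6S,7S,8R)-2,6,9-trimethyl-3,5-bis{[(Z)-2-methylbut-2-enoyl]oxy}-11-oxotricyclo[5.4.0.0^{2,8}]undec-9-en-6-yl]methyl (Z)-2-methylbut-2-enoate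
Conditions: 11 (6 equiv), 2,4,6‑Cl3C6H2COCl (6 equiv), Et3N (12 equiv), toluene, rt, 2 h; then 10, 80 °C, 36 h (no DMAP)
Reagents that add atoms: angelic acid 11, C/C=C(/C)C(=O)O (three angeloyl groups, delivered as its 2,4,6‑trichlorobenzoic mixed anhydride)
Why: Yamaguchi‑type esterification with the preformed mixed anhydride acylates the primary and the two neopentyl secondary hydroxyls, and leaving out DMAP and acid chloride activation avoids Z‑to‑E isomerisation to tiglates.

**Compound list**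
1 | (+)‑α‑longipinene, (1R,2S,7R,8R)-2,6,6,9-tetramethyltricyclo[5.4.0.0^{2,8}]undec-9-ene | CC1(C)[C@@H]2[C@H]3CC=C(C)[C@@H]2[C@@]3(C)CCC1 | starting material
2 | longiverbenone, (1R,2R,7S,8R)-2,6,6,9-tetramethyltricyclo[5.4.0.0^{2,8}]undec-9-en-11-one | CC1(C)[C@@H]2[C@H]3C(=O)C=C(C)[C@@H]2[C@@]3(C)CCC1 | intermediate
3 | (1R,2R,7S,8R)-2,6,6,9-tetramethyltricyclo[5.4.0.0^{2,8}]undeca-3,9-dien-11-one | CC1(C)[C@@H]2[C@H]3C(=O)C=C(C)[C@@H]2[C@@]3(C)C=CC1 | intermediate
4 | (1R,2R,7S,8R)-5-hydroxy-2,6,6,9-tetramethyltricyclo[5.4.0.0^{2,8}]undeca-3,9-dien-11-one (C5 epimer mixture) | CC1(C)[C@@H]2[C@H]3C(=O)C=C(C)[C@@H]2[C@@]3(C)C=CC1O | intermediate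
5 | (1R,2R,7S,8R)-2,6,6,9-tetramethyltricyclo[5.4.0.0^{2,8}]undeca-3,9-diene-5,11-dione | CC1(C)[C@@H]2[C@H]3C(=O)C=C(C)[C@@H]2[C@@]3(C)C=CC1=O | intermediate
6 | [(1R,2R,6S,7S,8R)-2,6,9-trimethyl-5,11-dioxotricyclo[5.4.0.0^{2,8}]undeca-3,9-dien-6-yl]methyl acetate | CC(=O)OC[C@]1(C)[C@@H]2[C@H]3C(=O)C=C(C)[C@@H]2[C@@]3(C)C=CC1=O | intermediate
7 | [(1R,2R,3R,6S,7S,8R)-2,6,9-trimethyl-5,11-dioxo-3-(4,4,5,5-tetramethyl-1,3,2-dioxaborolan-2-yl)tricyclo[5.4.0.0^{2,8}]undec-9-en-6-yl]methyl acetate | CC(=O)OC[C@]1(C)[C@@H]2[C@H]3C(=O)C=C(C)[C@@H]2[C@@]3(C)[C@H](B4OC(C)(C)C(C)(C)O4)CC1=O | intermediate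
8 | [(1R,2R,3R,6S,7S,8R)-3-hydroxy-2,6,9-trimethyl-5,11-dioxotricyclo[5.4.0.0^{2,8}]undec-9-en-6-yl]methyl acetate (3‑OH cis to CH2OAc) | CC(=O)OC[C@]1(C)[C@@H]2[C@H]3C(=O)C=C(C)[C@@H]2[C@@]3(C)[C@H](O)CC1=O | intermediate
9 | [(1R,2R,3R,5R,6S,7S,8R)-3,5-dihydroxy-2,6,9-trimethyl-11-oxotricyclo[5.4.0.0^{2,8}]undec-9-en-6-yl]methyl acetate (3‑OH and 5‑OH trans) | CC(=O)OC[C@]1(C)[C@@H]2[C@H]3C(=O)C=C(C)[C@@H]2[C@@]3(C)[C@H](O)C[C@H]1O | intermediate
10 | (1R,2R,3R,5R,6S,7S,8R)-3,5-dihydroxy-6-(hydroxymethyl)-2,6,9-trimethyltricyclo[5.4.0.0^{2,8}]undec-9-en-11-one | OC[C@]1(C)[C@@H]2[C@H]3C(=O)C=C(C)[C@@H]2[C@@]3(C)[C@H](O)C[C@H]1O | intermediate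
11 | angelic acid, (Z)-2-methylbut-2-enoic acid | C/C=C(/C)C(=O)O | starting material
12 | CNP0266467.1, the 3,5,6‑CH2 tris‑angelate of 10 | C/C=C(/C)C(=O)OC[C@]1(C)[C@@H]2[C@H]3C(=O)C=C(C)[C@@H]2[C@@]3(C)[C@H](OC(=O)/C(C)=C\C)C[C@H]1OC(=O)/C(C)=C\C | target

Stereocentres: C1, C2, C7 and C8 come from 1 and are never touched; C6 is set in step 4, C3 in step 5, C5 in step 6.

**Totals**
Total steps: 7. Longest linear sequence: 7 (linear from 1; 11 enters in step 7).

**Steps most likely to fail**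

Step 2 (dehydrogenation: low conversion, or the Δ4 regioisomer). The fallback sets out from 2 and comes back at 3. Aerobic decatungstate C–H oxidation (TBADT, O2, MeCN, 390 nm) converts the exposed C4 methylene into the 4,11‑dione F1. Kinetic deprotonation on the less hindered C3 side (LDA, THF, −78 °C) and trapping with PhNTf2 gives the Δ3 enol triflate F2. Reduction with Pd(OAc)2/PPh3, HCO2H and Bu3N in DMF removes the triflate and delivers 3, with the olefin position fixed by enolate chemistry instead of by the cobalt step.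

Step 4 (the proposed C–H acetoxylation: no turnover, or the wrong methyl). The fallback sets out from 5 and comes back at 6, using the known oxime‑directed chemistry. NH2OH·HCl/NaOAc in EtOH gives the 5,11‑dioxime F3. Pd(OAc)2, PhI(OAc)2 in AcOH/Ac2O at 80–100 °C acetylates both oximes in the flask and acetoxylates a C6 methyl through the palladacycle of the C5 O‑acetyl oxime, the C11 oxime having no β‑methyl; the acetoxymethyl bis(O‑acetyl oxime) F4 is separated from its C6 epimer by chromatography, because here the methyl choice is substrate‑controlled only. Trans‑oximation with 50% aqueous glyoxylic acid in THF restores both ketones and gives 6.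

Step 5 (conjugate borylation at a β‑carbon next to quaternary C2, and its facial control). The fallback sets out from 6 and comes back at 8, forming the C3–O bond by epoxidation. Amine‑catalysed asymmetric nucleophilic epoxidation (9‑amino‑9‑deoxy‑epi‑quinine·2TFA, 50% H2O2, dioxane) of the only enone with a β‑hydrogen gives the 3,4‑epoxy ketone F5 with the oxirane on the face of the CH2OAc group. SmI2 in THF/MeOH at −78 °C cleaves the Cα–O bond and gives 8.

**Further compounds**
F1 | step 2 | (1R,2R,7S,8R)-2,6,6,9-tetramethyltricyclo[5.4.0.0^{2,8}]undec-9-ene-4,11-dione | CC1(C)[C@@H]2[C@H]3C(=O)C=C(C)[C@@H]2[C@@]3(C)CC(=O)C1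
F2 | step 2 | (1R,2S,7S,8R)-2,6,6,9-tetramethyl-11-oxotricyclo[5.4.0.0^{2,8}]undeca-3,9-dien-4-yl trifluoromethanesulfonate | CC1(C)[C@@H]2[C@H]3C(=O)C=C(C)[C@@H]2[C@@]3(C)C=C(OS(=O)(=O)C(F)(F)F)C1
F3 | step 4 | (1R,2R,7S,8R)-2,6,6,9-tetramethyltricyclo[5.4.0.0^{2,8}]undeca-3,9-diene-5,11-dione dioxime (oxime geometry as formed) | CC1(C)[C@@H]2[C@H]3C(=NO)C=C(C)[C@@H]2[C@@]3(C)C=CC1=NO
F4 | step 4 | [(1R,2R,6R,7S,8R)-5,11-bis(acetoxyimino)-2,6,9-trimethyltricyclo[5.4.0.0^{2,8}]undeca-3,9-dien-6-yl]methyl acetate (same C6 geometry as 6) | CC(=O)OC[C@]1(C)[C@@H]2[C@H]3C(=NOC(C)=O)C=C(C)[C@@H]2[C@@]3(C)C=CC1=NOC(C)=O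
F5 | step 5 | [(1R,2R,3S,4S,6S,7S,8R)-3,4-epoxy-2,6,9-trimethyl-5,11-dioxotricyclo[5.4.0.0^{2,8}]undec-9-en-6-yl]methyl acetate | CC(=O)OC[C@]1(C)[C@@H]2[C@H]3C(=O)C=C(C)[C@@H]2[C@@]3(C)[C@@H]4O[C@@H]4C1=O
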